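(All runs are simulated for substances that don't exist, and the scatter is random.)

Plot ln(charged/left) for the starting material against time in each earlier run.

| setting | midnight | spring | flask |
|---|---|---|---|
| starting material | 0.20 M | 0.45 M | 0.30 M |
| second substrate | 1 equiv | 1 equiv | 1.00 equiv |
| coupling partner | 2.5 equiv | 2.5 equiv | 2.50 equiv |
| free catalyst | 0.25 mol% | 0.25 mol% | 0.25 mol% |
| remark | run made earlier | run made earlier |  |

| run | time / min | target / % | starting material / % |
|---|---|---|---|
| midnight | 0.250 | 1.3 | 99.4 |
| midnight | 0.667 | 1.2 | 98.3 |
| midnight | 1.33 | 2.8 | 96.1 |
| midnight | 2.00 | 4.1 | 95.1 |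
| midnight | 3.00 | 8.4 | 91.6 |
| midnight | 4.00 | 10.3 | 89.0 |
| midnight | 5.00 | 13.1 | 86.7 |
| spring | 0.667 | 4.0 | 95.8 |
| spring | 1.33 | 7.5 | 92.9 |
| spring | 2.00 | 10.3 | 88.9 |
| spring | 3.00 | 15.4 | 83.5 |
| spring | 4.00 | 21.6 | 77.4 |
| spring | 5.00 | 26.4 | 73.3 |

(standard deviation of a reading: 0.5 percentage points)

- on the list of suspects stand: second substrate + free catalyst <-> catalyst intermediate B; coupling partner + catalyst intermediate A -> free catalyst + target; coupling partner + free catalyst -> spent catalyst; coupling partner + catalyst intermediate B -> free catalyst + second product; starting material + free catalyst <-> catalyst intermediate A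

* apparent order in free catalyst when 30% of the starting material are converted (percent change of the rate of making target for one percent more free catalyst charged)

Take the slope s from the last reading of each run. The midnight run gives 0.0285 min⁻¹ and the spring run gives 0.0621 min⁻¹. That is a ratio of 2.18. Both runs carry the same loading, so the catalyst concentration E, charge times loading, rose 2.25-fold between them. Starting material, second substrate and coupling partner rose by that same factor, so these two runs do not part them from the catalyst. Take the catalyst as carrying it, as an assumption of this reckoning.

Now divide each slope by its E and average the two. This gives κ, the catalyst constant, the first-order slope per mole per litre of catalyst charged: 56.2 M⁻¹ min⁻¹.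

Next ask how the comparison drifts. In the spring run the slope up to 2.00 min is 0.0588 min⁻¹, and up to 5.00 min it is 0.0621 min⁻¹. The slope does not fall, so these readings show no catalyst loss beyond their scatter.

For the new flask, E is 7.50 × 10⁻⁴ M. My reckoning is rate = κ·E·[starting material], which puts 30% conversion at 8.47 min. With the charge of starting material held, [starting material] at that conversion is the same for any loading. One percent more catalyst then gives one percent more rate, so my order is one.

The forecast gives 1.05, a shade above mine: “Hence the order is slightly above one.”

The flask gives 1.0, and the forecast stands within its margin.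

    second substrate + free catalyst ⇌ catalyst intermediate B (K = 2.20 M⁻¹, k = 13000 M⁻¹ min⁻¹)
    coupling partner + catalyst intermediate A → free catalyst + target (k = 26.0 M⁻¹ min⁻¹)
    coupling partner + free catalyst → spent catalyst (k = 0.0180 M⁻¹ min⁻¹)
    coupling partner + catalyst intermediate B → free catalyst + second product (k = 110 M⁻¹ min⁻¹)
    starting material + free catalyst ⇌ catalyst intermediate A (K = 320 M⁻¹, k = 550 M⁻¹ min⁻¹)

In this flask, spent catalyst is 0.574% of the catalyst charged after 4.00 min. Put κ to use on this flask. It gave 8.47 min to reach 30%, a little later than the flask's 8.25 min. Run κ on to 40.0 min: it leaves 18.6% of the starting material, and the flask holds 6.21%.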